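**Plan** (azulene numbering: C1–C3 five-membered ring, C3a/C8a ring fusion, C4–C8 seven-membered ring; the target carries a 1,2-epoxide, methyls at C2 and C7, isopropyl at C4, the ester at C5 and the hydroxyl at C7)
- Retrosynthetic cuts, in order: the benzoate C–O bond and the epoxide; then the two cyclopentane bonds C3–C3a and C1–C8a in one [3+2] event; then the C8–C8a bond (one-carbon ring expansion), back to (R)-carvone.
- Enabling feature: C1–C2(Me)–C3 is tied to the seven-membered ring only at the adjacent carbons C3a and C8a, so the five-membered ring is the adduct of a 2-substituted allyl (trimethylenemethane) unit with the C3a=C8a olefin of a cycloheptenone. The carbonyl is placed at C8, where it activates the olefin, makes C8a correctable, serves to set the C7 carbinol and is then deleted.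
- Forward order: carvone → C5-oxygenated six-membered enone → seven-membered cross-conjugated dienone → [3+2] builds the five-membered ring → C8/C7 editing → olefin transposition, esterification, epoxidation.
- Stereochemistry: C4 from carvone; C5–O and C3a anti to the isopropyl group; C8a by equilibration; C7–O anti to the C5 silyloxy group; epoxide syn to the C7 hydroxyl.

Key step: step 8

Remark: in bicyclic compounds β is the face of the C4 isopropyl group and α the opposite face; "perhydroazulene" means the saturated bicyclo[5.3.0]decane skeleton.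

**Step 1**
Reactants: 1 (R)-(−)-carvone
Product: 2 (R)-carvotanacetone, (5R)-5-isopropyl-2-methylcyclohex-2-en-1-one
Conditions: H2 (1 atm), RhCl(PPh3)3 (cat.), toluene, 23 °C
Reagents that add atoms: none
Why: Homogeneous catalytic hydrogenation with RhCl(PPh3)3 should saturate the 1,1-disubstituted isopropenyl olefin chemoselectively and leave the trisubstituted conjugated enone and the C5 stereocentre untouched.

**Step 2**
Reactants: 2 (R)-carvotanacetone
Product: 3 (5R)-5-isopropyl-2-methylcyclohex-3-en-1-one (both C2 epimers)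
Conditions: KOtBu, t-BuOH/THF, 23 °C; then poured into AcOH/H2O, 0 °C
Reagents that add atoms: none
Why: Base-mediated deconjugation: γ-deprotonation gives the extended dienolate, and its kinetic protonation at the α-carbon should give the β,γ-unsaturated ketone; C5 is not touched and the C2 epimers converge in step 3.

**Step 3**
Reactants: 3 (5R)-5-isopropyl-2-methylcyclohex-3-en-1-one
Product: 5 (4R,5R)-4-hydroxy-5-isopropyl-2-methylcyclohex-2-en-1-one, via β,γ-epoxy ketone 4 (not isolated)
Conditions: mCPBA, NaHCO3, CH2Cl2, 0 °C; then Et3N, 23 °C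
Reagents that add atoms: 3-chloroperoxybenzoic acid (mCPBA), OOC(=O)c1cccc(Cl)c1
Why: Prilezhaev epoxidation of the only olefin should occur anti to the adjacent isopropyl group, and amine-induced E1cB opening of the β,γ-epoxy ketone then gives the γ-hydroxy enone with the hydroxyl trans to isopropyl.

**Step 4**
Reactants: 5 (4R,5R)-4-hydroxy-5-isopropyl-2-methylcyclohex-2-en-1-one
Product: 6 (4R,5R)-4-[(tert-butyldimethylsilyl)oxy]-5-isopropyl-2-methylcyclohex-2-en-1-one
Conditions: TBSCl, imidazole, DMF, 23 °C
Reagents that add atoms: tert-butyldimethylsilyl chloride, CC(C)(C)[Si](C)(C)Cl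
Why: Standard silyl ether formation protects the secondary alcohol for the basic, organometallic and hydride steps that follow.

**Step 5**
Reactants: 6 (4R,5R)-4-[(tert-butyldimethylsilyl)oxy]-5-isopropyl-2-methylcyclohex-2-en-1-one
Product: 7 1,6-trans tert-butyl{[6-isopropyl-3-methyl-4-(trimethylsilyloxy)cyclohexa-2,4-dien-1-yl]oxy}dimethylsilane
Conditions: LDA, THF, −78 °C; then TMSCl
Reagents that add atoms: chlorotrimethylsilane, C[Si](C)(C)Cl
Why: Kinetic deprotonation of the enone at the α'-methylene and O-silylation should give the cross-conjugated 2-silyloxy diene (kinetic silyl enol ether formation).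

**Step 6**
Reactants: 7 cross-conjugated silyl dienol ether
Product: 8 4-[(tert-butyldimethylsilyl)oxy]-5-isopropyl-2-methyl-1-(trimethylsilyloxy)bicyclo[4.1.0]hept-2-ene (cyclopropane anti to isopropyl)
Conditions: Et2Zn, CH2I2, CH2Cl2, 0 °C
Reagents that add atoms: diiodomethane, ICI
Why: Simmons–Smith cyclopropanation (Furukawa variant) should take place at the electron-rich silyl enol ether olefin and not at the conjugated trisubstituted one, on the face anti to the isopropyl group.

**Step 7**
Reactants: 8 siloxycyclopropane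
Product: 10 4,5-trans 4-[(tert-butyldimethylsilyl)oxy]-5-isopropyl-2-methylcyclohepta-2,6-dien-1-one, via β-chloro ketone 9 (not isolated)
Conditions: FeCl3, DMF, 0 °C; then NaOAc, MeOH, 65 °C
Reagents that add atoms: none
Why: Ito–Saegusa ring expansion: one-electron oxidation by FeCl3 cleaves the internal cyclopropane bond, the ring-expanded radical takes up chlorine, and acetate-induced E1cB elimination gives the cross-conjugated dienone; the two stereocentres are not involved.

**Step 8**
Reactants: 10 4,5-trans cycloheptadienone; 11 2-[(trimethylsilyl)methyl]allyl acetate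
Product: 12 cis-fused 5α-[(tert-butyldimethylsilyl)oxy]-4β-isopropyl-7-methyl-2-methylidene-1,2,3,3a,4,5,8,8a-octahydroazulen-8-one (3aβ-H,8aβ-H)
Conditions: Pd(OAc)2 (5 mol%), P(OiPr)3 (30 mol%), THF, 65 °C
Reagents that add atoms: none
Why: Zerovalent palladium formed from Pd(OAc)2 and the phosphite ionises the allylic acetate of 11, the acetate removes the silyl group, and the zwitterionic trimethylenemethane–palladium complex adds through its carbanionic CH2 to C6 of 10 (the future C3a); the enolate carbon C7 (the future C8a) then attacks the π-allylpalladium terminus and releases the catalyst. The closest known reaction type is the palladium-catalysed trimethylenemethane [3+2] cycloaddition to cyclopentenones and cycloheptenones. The cyclopentane closes in a 5-(enolexo)-exo-trig mode, the sequence being conjugate addition followed by intramolecular allylic alkylation. C3a is set by attack anti to the adjacent isopropyl group (control by the γ-substituent), and C8a is set cis to the new C3–C3a bond by the geometry of the five-membered ring closure; C8a lies α to the ketone and is corrected in step 9. The step needs site selectivity for the C6=C7 olefin over the C2=C3 olefin of 10, which the C2 methyl group should secure because 2-alkyl enones are poor acceptors for this nucleophile, and face selectivity, which the isopropyl group secures.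

**Step 9**
Reactants: 12 cis-fused methylidene enone
Product: 14 trans-fused 6β,7β-epoxy-5α-[(tert-butyldimethylsilyl)oxy]-4β-isopropyl-7α-methyl-2-methylideneperhydroazulen-8-one (3aβ-H,8aα-H), via cis-fused epoxy ketone 13 (not isolated)
Conditions: 30% H2O2, NaOH, MeOH, 0 °C; then DBU, CH2Cl2, 23 °C
Reagents that add atoms: hydrogen peroxide, OO
Why: Weitz–Scheffer nucleophilic epoxidation attacks only the enone, anti to the adjacent C5 silyloxy group (β-epoxide, which fixes C7–O); base equilibration at C8a, the only enolisable position, should then give the trans-fused ketone in which the C4, C3a and C8a substituents are all equatorial.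

**Step 10**
Reactants: 14 trans-fused epoxy ketone
Product: 15 5α-[(tert-butyldimethylsilyl)oxy]-4β-isopropyl-7α-methyl-2-methylideneperhydroazulene-7β,8-diol (3aβ-H,8aα-H; C8 epimers)
Conditions: LiAlH4, THF, 0 → 40 °C
Reagents that add atoms: none
Why: Hydride reduction of the ketone and SN2 hydride opening of the trisubstituted epoxide at its secondary carbon C6 should give the tertiary C7 alcohol with its C–O bond, and so its configuration, untouched; the C8 carbinol configuration is of no consequence.

**Step 11**
Reactants: 15 7β,8-diol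
Product: 16 8-O-(phenoxythiocarbonyl) derivative of 15
Conditions: PhOC(S)Cl, pyridine, DMAP (cat.), CH2Cl2, 23 °C
Reagents that add atoms: O-phenyl chlorothionoformate, S=C(Cl)Oc1ccccc1
Why: Thioacylation should take place at the secondary C8 hydroxyl only, the tertiary C7 hydroxyl being too hindered (first stage of the Barton–McCombie deoxygenation).

**Step 12**
Reactants: 16 C8 thionocarbonate
Product: 17 5α-[(tert-butyldimethylsilyl)oxy]-4β-isopropyl-7α-methyl-2-methylideneperhydroazulen-7β-ol (3aβ-H,8aα-H)
Conditions: Bu3SnH, AIBN (cat.), toluene, 90 °C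
Reagents that add atoms: none
Why: Barton–McCombie radical deoxygenation replaces the C8 oxygen by hydrogen through a secondary radical that has no fragmentation path; no stereocentre is formed.

**Step 13**
Reactants: 17 exocyclic olefin with free C7 hydroxyl
Product: 18 5α-[(tert-butyldimethylsilyl)oxy]-4β-isopropyl-2,7α-dimethyl-3,3a,4,5,6,7,8,8a-octahydroazulen-7β-ol (3aβ-H,8aα-H; C1=C2 olefin)
Conditions: [Ir{2-(2,4-difluorophenyl)-5-(trifluoromethyl)pyridine-C,N}2{5,5'-bis(trifluoromethyl)-2,2'-bipyridine}]PF6 (2 mol%), 2,4,6-triisopropylbenzenethiol (10 mol%), 2,4,6-collidine (20 mol%), PhCF3, blue LEDs, 23 °C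
Reagents that add atoms: none
Why: Proposed new method: hydroxyl-directed olefin transposition, in which proton-coupled electron transfer from the collidine-bound tertiary O–H to the excited photocatalyst gives the C7 alkoxy radical, 1,5-hydrogen atom transfer through a six-membered transition state takes the allylic C1–H (the ring allylic C3–H is out of reach, and the reachable tertiary C3a–H and C4–H are not allylic), and the thiol returns a hydrogen atom to the exocyclic terminus of the allyl radical so that the more substituted C1=C2 olefin results in a redox-neutral cycle; the closest known reaction types are the photocatalytic alkoxy-radical isomerisation of cyclic alcohols by β-scission and the δ-C–H functionalisation of alcohols by alkoxy-radical 1,5-hydrogen transfer.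

**Step 14**
Reactants: 18 C5 silyl ether
Product: 19 4β-isopropyl-2,7α-dimethyl-3,3a,4,5,6,7,8,8a-octahydroazulene-5α,7β-diol (3aβ-H,8aα-H)
Conditions: TBAF, THF, 23 °C
Reagents that add atoms: none
Why: Fluoride-induced desilylation frees the secondary C5 hydroxyl without touching the olefin or the tertiary alcohol.

**Step 15**
Reactants: 19 5α,7β-diol; 20 4-[(tert-butyldimethylsilyl)oxy]benzoic acid
Product: 21 7β-hydroxy-4β-isopropyl-2,7α-dimethyl-3,3a,4,5,6,7,8,8a-octahydroazulen-5α-yl 4-[(tert-butyldimethylsilyl)oxy]benzoate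
Conditions: EDC·HCl, DMAP, CH2Cl2, 23 °C
Reagents that add atoms: none
Why: Steglich esterification should acylate the secondary C5 hydroxyl with retention and leave the tertiary C7 hydroxyl free; the silyl ether prevents self-condensation of the phenolic acid.

**Step 16**
Reactants: 21 olefinic hydroxy ester
Product: 22 1β,2β-epoxy-7β-hydroxy-4β-isopropyl-2α,7α-dimethylperhydroazulen-5α-yl 4-[(tert-butyldimethylsilyl)oxy]benzoate (3aβ-H,8aα-H)
Conditions: VO(acac)2 (cat.), t-BuOOH, CH2Cl2, 0 → 23 °C
Reagents that add atoms: tert-butyl hydroperoxide, CC(C)(C)OO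
Why: Hydroxyl-directed vanadium-catalysed epoxidation should deliver oxygen to the C1=C2 olefin from the face of the C7 hydroxyl (β), which sets C1 and C2; the product is stable because the syn hydroxyl cannot open the epoxide from the rear.

**Step 17**
Reactants: 22 silyl-protected epoxy ester
Product: 23 target, 1β,2β-epoxy-7β-hydroxy-4β-isopropyl-2α,7α-dimethylperhydroazulen-5α-yl 4-hydroxybenzoate
Conditions: TBAF, AcOH, THF, 0 °C
Reagents that add atoms: none
Why: Buffered fluoride cleaves the aryl silyl ether selectively and should leave the ester, the epoxide and the tertiary alcohol intact.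

**Compound list**
1 | (R)-(−)-carvone, (5R)-2-methyl-5-(prop-1-en-2-yl)cyclohex-2-en-1-one | CC(=C)[C@H]1CC(=O)C(C)=CC1 | starting material
2 | (R)-carvotanacetone, (5R)-5-isopropyl-2-methylcyclohex-2-en-1-one | CC(C)[C@H]1CC(=O)C(C)=CC1 | intermediate
3 | (5R)-5-isopropyl-2-methylcyclohex-3-en-1-one (both C2 epimers) | CC(C)[C@H]1CC(=O)C(C)C=C1 | intermediate
4 | 3,4-epoxy-5-isopropyl-2-methylcyclohexan-1-one, epoxide trans to isopropyl (both C2 epimers) | CC(C)[C@H]1CC(=O)C(C)[C@@H]2O[C@H]12 | intermediate (not isolated)
5 | (4R,5R)-4-hydroxy-5-isopropyl-2-methylcyclohex-2-en-1-one | CC(C)[C@H]1CC(=O)C(C)=C[C@@H]1O | intermediate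
6 | (4R,5R)-4-[(tert-butyldimethylsilyl)oxy]-5-isopropyl-2-methylcyclohex-2-en-1-one | CC(C)[C@H]1CC(=O)C(C)=C[C@@H]1O[Si](C)(C)C(C)(C)C | intermediate
7 | 1,6-trans tert-butyl{[6-isopropyl-3-methyl-4-(trimethylsilyloxy)cyclohexa-2,4-dien-1-yl]oxy}dimethylsilane | CC(C)[C@H]1C=C(O[Si](C)(C)C)C(C)=C[C@@H]1O[Si](C)(C)C(C)(C)C | intermediate
8 | 4-[(tert-butyldimethylsilyl)oxy]-5-isopropyl-2-methyl-1-(trimethylsilyloxy)bicyclo[4.1.0]hept-2-ene, cyclopropane anti to isopropyl | CC(C)[C@H]1[C@@H]2C[C@]2(O[Si](C)(C)C)C(C)=C[C@@H]1O[Si](C)(C)C(C)(C)C | intermediate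
9 | 4,5-trans 4-[(tert-butyldimethylsilyl)oxy]-6-chloro-5-isopropyl-2-methylcyclohept-2-en-1-one (both C6 epimers) | CC(C)[C@H]1C(Cl)CC(=O)C(C)=C[C@@H]1O[Si](C)(C)C(C)(C)C | intermediate (not isolated)
10 | 4,5-trans 4-[(tert-butyldimethylsilyl)oxy]-5-isopropyl-2-methylcyclohepta-2,6-dien-1-one | CC(C)[C@H]1C=CC(=O)C(C)=C[C@@H]1O[Si](C)(C)C(C)(C)C | intermediate
11 | 2-[(trimethylsilyl)methyl]allyl acetate | C[Si](C)(C)CC(=C)COC(C)=O | starting material
12 | cis-fused 5α-[(tert-butyldimethylsilyl)oxy]-4β-isopropyl-7-methyl-2-methylidene-1,2,3,3a,4,5,8,8a-octahydroazulen-8-one (3aβ-H,8aβ-H) | CC(C)[C@H]1[C@@H]2CC(=C)C[C@@H]2C(=O)C(C)=C[C@@H]1O[Si](C)(C)C(C)(C)C | intermediate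
13 | cis-fused 6β,7β-epoxy-5α-[(tert-butyldimethylsilyl)oxy]-4β-isopropyl-7α-methyl-2-methylideneperhydroazulen-8-one (3aβ-H,8aβ-H) | CC(C)[C@H]1[C@@H]2CC(=C)C[C@@H]2C(=O)[C@@]3(C)O[C@H]3[C@@H]1O[Si](C)(C)C(C)(C)C | intermediate (not isolated)
14 | trans-fused 6β,7β-epoxy-5α-[(tert-butyldimethylsilyl)oxy]-4β-isopropyl-7α-methyl-2-methylideneperhydroazulen-8-one (3aβ-H,8aα-H) | CC(C)[C@H]1[C@@H]2CC(=C)C[C@H]2C(=O)[C@@]3(C)O[C@H]3[C@@H]1O[Si](C)(C)C(C)(C)C | intermediate
15 | 5α-[(tert-butyldimethylsilyl)oxy]-4β-isopropyl-7α-methyl-2-methylideneperhydroazulene-7β,8-diol (3aβ-H,8aα-H; C8 epimers) | CC(C)[C@H]1[C@@H]2CC(=C)C[C@H]2C(O)[C@@](C)(O)C[C@@H]1O[Si](C)(C)C(C)(C)C | intermediate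
16 | 8-O-(phenoxythiocarbonyl) derivative of 15 | CC(C)[C@H]1[C@@H]2CC(=C)C[C@H]2C(OC(=S)Oc2ccccc2)[C@@](C)(O)C[C@@H]1O[Si](C)(C)C(C)(C)C | intermediate
17 | 5α-[(tert-butyldimethylsilyl)oxy]-4β-isopropyl-7α-methyl-2-methylideneperhydroazulen-7β-ol (3aβ-H,8aα-H) | CC(C)[C@H]1[C@@H]2CC(=C)C[C@H]2C[C@@](C)(O)C[C@@H]1O[Si](C)(C)C(C)(C)C | intermediate
18 | 5α-[(tert-butyldimethylsilyl)oxy]-4β-isopropyl-2,7α-dimethyl-3,3a,4,5,6,7,8,8a-octahydroazulen-7β-ol (3aβ-H,8aα-H) | CC(C)[C@H]1[C@@H]2CC(C)=C[C@H]2C[C@@](C)(O)C[C@@H]1O[Si](C)(C)C(C)(C)C | intermediate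
19 | 4β-isopropyl-2,7α-dimethyl-3,3a,4,5,6,7,8,8a-octahydroazulene-5α,7β-diol (3aβ-H,8aα-H) | CC(C)[C@H]1[C@@H]2CC(C)=C[C@H]2C[C@@](C)(O)C[C@@H]1O | intermediate
20 | 4-[(tert-butyldimethylsilyl)oxy]benzoic acid | CC(C)(C)[Si](C)(C)Oc1ccc(cc1)C(O)=O | starting material
21 | 7β-hydroxy-4β-isopropyl-2,7α-dimethyl-3,3a,4,5,6,7,8,8a-octahydroazulen-5α-yl 4-[(tert-butyldimethylsilyl)oxy]benzoate | CC(C)[C@H]1[C@@H]2CC(C)=C[C@H]2C[C@@](C)(O)C[C@@H]1OC(=O)c1ccc(O[Si](C)(C)C(C)(C)C)cc1 | intermediate
22 | 1β,2β-epoxy-7β-hydroxy-4β-isopropyl-2α,7α-dimethylperhydroazulen-5α-yl 4-[(tert-butyldimethylsilyl)oxy]benzoate (3aβ-H,8aα-H) | CC(C)[C@H]1[C@@H]2C[C@@]3(C)O[C@H]3[C@H]2C[C@@](C)(O)C[C@@H]1OC(=O)c1ccc(O[Si](C)(C)C(C)(C)C)cc1 | intermediate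
23 | 1β,2β-epoxy-7β-hydroxy-4β-isopropyl-2α,7α-dimethylperhydroazulen-5α-yl 4-hydroxybenzoate (3aβ-H,8aα-H) | CC(C)[C@H]1[C@@H]2C[C@@]3(C)O[C@H]3[C@H]2C[C@@](C)(O)C[C@@H]1OC(=O)c1ccc(O)cc1 | target

**Count**
Total step count: 17. Longest linear sequence: 17 steps (1 → 23); 11 and 20 are bought.

**Steps most likely to fail, with fallbacks**

1. Step 13 (Proposed new method). What may go wrong: β-scission of the alkoxy radical with opening of the seven-membered ring, or undirected isomerisation by thiyl radicals that erodes the regiocontrol. Fallback with known chemistry: setting out from 17, Riley oxidation (SeO2, t-BuOOH, CH2Cl2) should hydroxylate the ring allylic position C1, the one remote from the isopropyl group, to give the 2-methylidene-1-ol F1. Mitsunobu reaction of the allylic alcohol F1 with 2-nitrobenzenesulfonylhydrazide (PPh3, diethyl azodicarboxylate, N-methylmorpholine, THF, −30 °C) gives the N-alkyl-N-sulfonylhydrazine F2. On warming to 23 °C this loses the sulfinic acid to give the allylic diazene F3. Retro-ene loss of dinitrogen then puts hydrogen on the exocyclic carbon and the double bond at C1=C2, which comes back to the route at 18.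

2. Step 8 (key step). What may go wrong: conjugate addition to the 2-methyl enone unit or to both enone units, poor facial selectivity, or protodesilylation of the donor before cycloaddition. Fallback: setting out from 10, Hosomi–Sakurai conjugate allylation with 2-(chloromethyl)-3-(trimethylsilyl)prop-1-ene (TiCl4, CH2Cl2, −78 °C) should give the 6-[2-(chloromethyl)allyl] ketone F4, again by attack anti to the isopropyl group. Intramolecular enolate alkylation of the allylic chloride F4 (KOtBu, THF, 0 °C) then closes the five-membered ring and comes back to the route at 12.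

3. Step 16. What may go wrong: poor facial selectivity if the tertiary hydroxyl is too remote to bind and deliver the oxidant, or acid-promoted opening of the trisubstituted epoxide. Fallback: setting out from 21, Shi epoxidation (fructose-derived ketone catalyst of the enantiomeric series that attacks the β face, Oxone, K2CO3 buffer, MeCN/H2O, 0 °C) puts the facial choice under reagent control and comes back to the route at 22; no new compound arises.

**Further compounds**
F1 | step 13 | 5α-[(tert-butyldimethylsilyl)oxy]-4β-isopropyl-7α-methyl-2-methylideneperhydroazulene-1,7β-diol (3aβ-H,8aα-H; C1 epimers) | CC(C)[C@H]1[C@@H]2CC(=C)C(O)[C@H]2C[C@@](C)(O)C[C@@H]1O[Si](C)(C)C(C)(C)C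
F2 | step 13 | N-(perhydroazulen-1-yl)-N-(2-nitrobenzenesulfonyl)hydrazine derived from F1 | CC(C)[C@H]1[C@@H]2CC(=C)C(N(N)S(=O)(=O)c3ccccc3[N+]([O-])=O)[C@H]2C[C@@](C)(O)C[C@@H]1O[Si](C)(C)C(C)(C)C
F3 | step 13 | C1 monoalkyl diazene derived from F2 | CC(C)[C@H]1[C@@H]2CC(=C)C(N=N)[C@H]2C[C@@](C)(O)C[C@@H]1O[Si](C)(C)C(C)(C)C
F4 | step 8 | 4-[(tert-butyldimethylsilyl)oxy]-6-[2-(chloromethyl)prop-2-en-1-yl]-5-isopropyl-2-methylcyclohept-2-en-1-one (4,5-trans; 5,6-trans) | CC(C)[C@H]1[C@H](CC(=C)CCl)CC(=O)C(C)=C[C@@H]1O[Si](C)(C)C(C)(C)C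
F0 | step 16 | none | none
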